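You asked for a quick number, and I took your hunch as the forecast to beat.

| setting | cedar | birch | flask |
|---|---|---|---|
| substrate | 0.81 M | 0.81 M | 0.81 M |
| reagent | 1.62 M | 0.81 M | 1.62 M |
| free catalyst | 18 mM | 18 mM | 18 mM |
| second catalyst | 2 mM | 2 mM | 2.0 mM |
| impurity | 9.9 mM | 9.9 mM | 9.9 mM |
| remark | the very flask that is asked about, followed so far | run made earlier |  |

- cedar (time / min: product / %): 1.33: 0; 2.00: 2; 4.00: 3; 6.00: 9; 10.0: 20; 15.0: 30
- birch (time / min: product / %): 3.00: 1; 5.00: 3; 8.00: 9; 15.0: 23; 25.0: 38; 40.0: 55

(standard deviation of a reading: 1.5 percentage points)

- steps that have been proposed: free catalyst + impurity -> spent catalyst; substrate + free catalyst <-> free catalyst + intermediate; reagent + second catalyst + intermediate -> second catalyst + product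
- no earlier run changes the charge of free catalyst; that part of a forecast is a guess
- "the catalyst" is free catalyst with its forms; second catalyst is a second catalyst
- what has left substrate counts as converted, also if it is not yet product

- apparent order in reagent when 30% of the substrate are converted (percent change of the rate of making product for one percent more reagent charged)
- apparent order in free catalyst when 30% of the substrate are converted (percent change of the rate of making product for one percent more free catalyst charged)

I compared the cedar and birch runs from the same product reading, 9% in cedar and 9% in birch. Cedar, with more reagent, climbed faster.

rate in cedar / rate in birch = 1.38

order in reagent = ln(rate ratio) / ln(c(reagent) in cedar / c(reagent) in birch) = 0.459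

With a scatter of 1.5 percentage points on each reading, and with equal product standing in for equal conversion, this is a rough reading.

The proposed steps form a chain: free catalyst turns substrate into intermediate, then reagent and second catalyst drain it. While intermediate stays near steady, I took the two steps to share one unit of control (degree of rate control), so the order in reagent and the order in working free catalyst add to about 1. I also assumed that impurity removes free catalyst quickly, one for one. One percent more charged then means more than one percent more working, by the poison gain, the charge of free catalyst over what survives the impurity:

poison gain = c(free catalyst) / (c(free catalyst) − c(impurity)) = 2.22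

order in free catalyst = poison gain × (1 − order in reagent) = 1.20

The forecast gave 0.15 for reagent and 1.8 for free catalyst, holding that “Conversion therefore appears mainly limited by the catalysed first step”. My reagent order stood higher and my catalyst order lower.

The flask gave 0.37 for reagent and 1.5 for free catalyst.

    free catalyst + impurity → spent catalyst (k = 72.2 M⁻¹ s⁻¹)
    substrate + free catalyst ⇌ free catalyst + intermediate (K = 2.00, k = 0.0837 M⁻¹ s⁻¹)
    reagent + second catalyst + intermediate → second catalyst + product (k = 1.03 M⁻² s⁻¹)

Dividing the flask's catalyst order by the poison gain left 0.685, and adding its reagent order gave 1.05. The loss of free catalyst to impurity raised the catalyst order: the same run without that loss, whose poison gain is 1, had orders of 0.41 in free catalyst and 0.63 in reagent, which add to 1.04.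

All runs are calculated for substances that don't exist; noise was put on by code.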